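The quinone ring is numbered C1 (C=O), C2 (OAc), C3 (aryl), C4 (C=O), C5 (H), C6 (aryl). It is cut at the C1–C6 bond: C1–C4, with their three oxygens and the C3 aryl group, are a squarate-derived cyclobutenone, and C5–C6 is a styryl group on C4. Heating this 4-hydroxy-4-styrylcyclobutenone opens the four-membered ring to a dienylketene that recloses as the fully substituted six-membered ring, so the 1,2,4-oxygenation and the para-diaryl pattern are set before the step. The precursor is racemic 4-hydroxy-2-isopropoxy-3-aryl-4-[(E)-styryl]cyclobutenone with both phenols as TBS ethers.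

Key step: step 4

Remark: Ar = 4-(tert-butyldimethylsilyloxy)phenyl. Hydroquinone and quinone names use the C1–C6 numbering above. Compounds 5, 6, 9, 10 and 12 are racemic (9 as a diastereomer mixture), which is immaterial because these centres are destroyed and the target is achiral. Compounds 1, 3 and 7 are taken as commercial.

Step 1
Reactants: 1 4-(tert-butyldimethylsilyloxy)benzaldehyde
Product: 2 (E)-tert-butyl[4-(2-iodovinyl)phenoxy]dimethylsilane
Conditions: CHI3, CrCl2, THF, 0 °C → rt
Reagents that add atoms: iodoform, IC(I)I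
Why: Takai olefination, in which CrCl2 (divalent chromium) reduces iodoform to a geminal dichromium carbenoid that adds to the aryl aldehyde and eliminates to the (E)-vinyl iodide without touching the aryl silyl ether, and any minor Z isomer would be harmless because this alkene geometry is erased in step 4.

Step 2
Reactants: 2 (E)-tert-butyl[4-(2-iodovinyl)phenoxy]dimethylsilane; 3 diisopropyl squarate
Product: 6 2,3-diisopropoxy-4-[(E)-2-Ar-vinyl]-4-(trimethylsilyloxy)cyclobut-2-en-1-one (racemic), via vinyllithium 4 (not isolated), via lithium alkoxide 5 (not isolated)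
Conditions: t-BuLi (2 equiv), Et2O, −78 °C; then 3, THF, −78 °C; then TMSCl, −78 → 0 °C
Reagents that add atoms: chlorotrimethylsilane, C[Si](C)(C)Cl
Why: Iodine–lithium exchange with retention of the E geometry, 1,2-addition of the vinyllithium to one of the two equivalent squarate carbonyls (the carbinol centre forms as a racemate) and in situ O-silylation of the tertiary lithium alkoxide should give a carbinol-protected cyclobutenone whose remaining carbonyl can accept a second organolithium.

Step 3
Reactants: 6 2,3-diisopropoxy-4-[(E)-2-Ar-vinyl]-4-(trimethylsilyloxy)cyclobut-2-en-1-one; 7 (4-bromophenoxy)-tert-butyldimethylsilane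
Product: 10 4-hydroxy-2-isopropoxy-3-Ar-4-[(E)-2-Ar-vinyl]cyclobut-2-en-1-one (racemic), via aryllithium 8 (not isolated), via carbinol alkoxide 9 (not isolated)
Conditions: 7, n-BuLi, THF, −78 °C; then 6, −78 °C; then 1 M HCl, THF, 0 °C → rt
Reagents that add atoms: water, O
Why: Bromine–lithium exchange and 1,2-addition to the vinylogous ester carbonyl give tertiary carbinol 9, whose hydroxyl ionises in dilute acid with help from the enol ether oxygen so that water enters at the isopropoxy-bearing carbon at the far end of the allyl cation (the one bonded to the styryl carbinol) and isopropanol leaves, which transposes the enone and puts the aryl group on the ring carbon next to the carbinol, while the same acid hydrolyses the labile tertiary TMS ether and should spare the aryl TBS ethers (organolithium addition followed by acid-mediated allylic transposition and ketal hydrolysis).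

Step 4
Reactants: 10 4-hydroxy-2-isopropoxy-3-Ar-4-[(E)-2-Ar-vinyl]cyclobut-2-en-1-one
Product: 13 2-isopropoxy-3,6-bis(Ar)benzene-1,4-diol, via dienylketene 11 (not isolated), via cyclohexadienone 12 (not isolated)
Conditions: degassed toluene, 110 °C, argon
Reagents that add atoms: none
Why: Heating breaks the C1–C4 bond of 10 in a conrotatory 4π electrocyclic opening in which the donor hydroxyl turns outward, so the styryl group lies on the same side as the ketene in dienylketene 11. The ketene carbon C1 then bonds to the aryl-bearing styryl terminus C6 in a thermally allowed disrotatory 6π electrocyclisation that closes the six-membered carbocycle as cyclohexadienone 12, and enolisation of its C6–H gives the aromatic hydroquinone 13. The closest known reaction type is the thermal ring expansion of 4-alkenyl-4-hydroxycyclobutenones to hydroquinones (Moore rearrangement). No stereocentre results, because the C4 centre of 10 and the transient C6 centre of 12 both become sp2, so neither the racemic nature of 10 nor the alkene geometry matters. The selectivity needed is torquoselectivity (hydroxyl out, styryl in), secured by the strong outward preference of an oxygen donor at C4, and constitutional fidelity, secured because only a C4 substituent can reach the ketene carbon, so the C3 aryl group is a spectator and ends para to the C6 aryl group. Aromatisation makes the sequence irreversible, and the degassed solvent should keep the electron-rich hydroquinone from oxidising before step 5.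

Step 5
Reactants: 13 2-isopropoxy-3,6-bis(Ar)benzene-1,4-diol
Product: 14 2-isopropoxy-3,6-bis(Ar)-1,4-benzoquinone
Conditions: Ag2O, Et2O, rt
Reagents that add atoms: none
Why: Two-electron oxidation of a hydroquinone to the para-quinone by Ag2O is mild and neutral, so the aryl silyl ethers and the isopropyl enol ether should be unaffected.

Step 6
Reactants: 14 2-isopropoxy-3,6-bis(Ar)-1,4-benzoquinone
Product: 16 2-hydroxy-3,6-bis(Ar)-1,4-benzoquinone, via dichloroborate 15 (not isolated)
Conditions: BCl3, CH2Cl2, −78 °C; then H2O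
Reagents that add atoms: none
Why: Lewis-acid ether dealkylation, in which BCl3 binds the C1 carbonyl and C2 ether oxygens of the vinylogous ester and chloride removes the secondary isopropyl group as 2-chloropropane at low temperature, the dichloroborate 15 being hydrolysed on work-up, while the weakly basic aryl silyl ether oxygens should not compete at −78 °C.

Step 7
Reactants: 16 2-hydroxy-3,6-bis(Ar)-1,4-benzoquinone
Product: 17 2-acetoxy-3,6-bis(Ar)-1,4-benzoquinone
Conditions: Ac2O, pyridine, CH2Cl2, 0 °C
Reagents that add atoms: acetic anhydride, CC(=O)OC(C)=O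
Why: O-acylation of the acidic hydroxyquinone (a vinylogous carboxylic acid) with Ac2O and pyridine is standard, and because both phenols are silylated the acetyl group can only go to the C2 oxygen.

Step 8
Reactants: 17 2-acetoxy-3,6-bis(Ar)-1,4-benzoquinone
Product: 18 Neonambiquinone A, 2-acetoxy-3,6-bis(4-hydroxyphenyl)-1,4-benzoquinone
Conditions: Bu4NF, AcOH (1:1), THF, 0 °C
Reagents that add atoms: none
Why: Fluoride-induced cleavage of aryl silyl ethers is fast because phenoxide leaves silicon readily, and buffering with AcOH protonates each phenoxide at once and keeps the medium non-basic, so the easily transferred acetyl group of the vinylogous anhydride should stay on the C2 oxygen.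

Compound list
1 | 4-(tert-butyldimethylsilyloxy)benzaldehyde | CC(C)(C)[Si](C)(C)Oc1ccc(C=O)cc1 | starting material
2 | (E)-tert-butyl[4-(2-iodovinyl)phenoxy]dimethylsilane | CC(C)(C)[Si](C)(C)Oc1ccc(/C=C/I)cc1 | intermediate
3 | diisopropyl squarate (3,4-diisopropoxycyclobut-3-ene-1,2-dione) | CC(C)OC1=C(OC(C)C)C(=O)C1=O | starting material
4 | (E)-2-[4-(tert-butyldimethylsilyloxy)phenyl]vinyllithium | [Li]/C=C/c1ccc(O[Si](C)(C)C(C)(C)C)cc1 | intermediate
5 | lithium 2,3-diisopropoxy-4-oxo-1-[(E)-2-Ar-vinyl]cyclobut-2-en-1-olate (racemic) | CC(C)OC1=C(OC(C)C)C(O[Li])(/C=C/c2ccc(O[Si](C)(C)C(C)(C)C)cc2)C1=O | intermediate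
6 | 2,3-diisopropoxy-4-[(E)-2-Ar-vinyl]-4-(trimethylsilyloxy)cyclobut-2-en-1-one (racemic) | CC(C)OC1=C(OC(C)C)C(O[Si](C)(C)C)(/C=C/c2ccc(O[Si](C)(C)C(C)(C)C)cc2)C1=O | intermediate
7 | (4-bromophenoxy)-tert-butyldimethylsilane | CC(C)(C)[Si](C)(C)Oc1ccc(Br)cc1 | starting material
8 | 4-(tert-butyldimethylsilyloxy)phenyllithium | [Li]c1ccc(O[Si](C)(C)C(C)(C)C)cc1 | intermediate
9 | lithium 1-Ar-2,3-diisopropoxy-4-[(E)-2-Ar-vinyl]-4-(trimethylsilyloxy)cyclobut-2-en-1-olate (racemic, diastereomer mixture) | CC(C)OC1=C(OC(C)C)C(O[Si](C)(C)C)(/C=C/c2ccc(O[Si](C)(C)C(C)(C)C)cc2)C1(O[Li])c1ccc(O[Si](C)(C)C(C)(C)C)cc1 | intermediate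
10 | 4-hydroxy-2-isopropoxy-3-Ar-4-[(E)-2-Ar-vinyl]cyclobut-2-en-1-one (racemic) | CC(C)OC1=C(c2ccc(O[Si](C)(C)C(C)(C)C)cc2)C(O)(/C=C/c2ccc(O[Si](C)(C)C(C)(C)C)cc2)C1=O | intermediate
11 | (3E,5E)-4-hydroxy-2-isopropoxy-3,6-bis(Ar)hexa-1,3,5-trien-1-one (dienylketene, styryl group cis to the ketene-bearing carbon) | CC(C)OC(=C=O)/C(c1ccc(O[Si](C)(C)C(C)(C)C)cc1)=C(O)\C=C\c1ccc(O[Si](C)(C)C(C)(C)C)cc1 | intermediate
12 | 4-hydroxy-2-isopropoxy-3,6-bis(Ar)cyclohexa-2,4-dien-1-one (racemic) | CC(C)OC1=C(c2ccc(O[Si](C)(C)C(C)(C)C)cc2)C(O)=CC(c2ccc(O[Si](C)(C)C(C)(C)C)cc2)C1=O | intermediate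
13 | 2-isopropoxy-3,6-bis(Ar)benzene-1,4-diol | CC(C)Oc1c(O)c(-c2ccc(O[Si](C)(C)C(C)(C)C)cc2)cc(O)c1-c1ccc(O[Si](C)(C)C(C)(C)C)cc1 | intermediate
14 | 2-isopropoxy-3,6-bis(Ar)-1,4-benzoquinone | CC(C)OC1=C(c2ccc(O[Si](C)(C)C(C)(C)C)cc2)C(=O)C=C(c2ccc(O[Si](C)(C)C(C)(C)C)cc2)C1=O | intermediate
15 | 2-(dichloroboryloxy)-3,6-bis(Ar)-1,4-benzoquinone | ClB(Cl)OC1=C(c2ccc(O[Si](C)(C)C(C)(C)C)cc2)C(=O)C=C(c2ccc(O[Si](C)(C)C(C)(C)C)cc2)C1=O | intermediate
16 | 2-hydroxy-3,6-bis(Ar)-1,4-benzoquinone | OC1=C(c2ccc(O[Si](C)(C)C(C)(C)C)cc2)C(=O)C=C(c2ccc(O[Si](C)(C)C(C)(C)C)cc2)C1=O | intermediate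
17 | 2-acetoxy-3,6-bis(Ar)-1,4-benzoquinone | CC(=O)OC1=C(c2ccc(O[Si](C)(C)C(C)(C)C)cc2)C(=O)C=C(c2ccc(O[Si](C)(C)C(C)(C)C)cc2)C1=O | intermediate
18 | Neonambiquinone A, 2-acetoxy-3,6-bis(4-hydroxyphenyl)-1,4-benzoquinone | CC(=O)OC1=C(c2ccc(O)cc2)C(=O)C=C(c2ccc(O)cc2)C1=O | target

Total step count: 8.
Longest linear sequence: 8 steps (1 to 18). Squarate 3 and aryl bromide 7 enter in steps 2 and 3 without steps of their own.

Steps most likely to fail

Step 4. The hydroxyl may rotate inward in part, or the ketene may be intercepted by the free tertiary hydroxyl of a second molecule or by traces of water before it closes. The electron-rich hydroquinone may also degrade on prolonged heating. The fallback sets out from 10 and comes back at 13. Silylation of the tertiary hydroxyl (TMSCl, imidazole, DMF, 0 °C) should give 2-isopropoxy-3-Ar-4-[(E)-2-Ar-vinyl]-4-(trimethylsilyloxy)cyclobut-2-en-1-one F1, which has no free hydroxyl to trap the ketene. Thermolysis in toluene at 110 °C should then give 2-isopropoxy-3,6-bis(Ar)-4-(trimethylsilyloxy)phenol F2 by the same opening and closure, with the silyloxy group rotating outward. Brief treatment with 1 M HCl in THF at 0 °C should cleave only the aryl trimethylsilyl ether and return 13.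

Step 6. Chloride may add to the unsubstituted C5 position of the electrophilic quinone, or the Lewis acid may begin to strip the aryl silyl ethers before dealkylation is complete. The fallback sets out from 13 and comes back at 16, reversing the order of oxidation and dealkylation. BCl3 (CH2Cl2, −78 → 0 °C) is applied to the hydroquinone, where the C1 hydroxyl forms an aryloxyboron chelate with the neighbouring C2 ether oxygen and directs removal of the isopropyl group. This should give 3,6-bis(Ar)benzene-1,2,4-triol F3. Oxidation with Ag2O in Et2O should then give 16 directly, so no quinone ever meets the Lewis acid or chloride.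

Step 8. The acetyl group of the vinylogous anhydride may be transferred to fluoride, to liberated phenoxide or to water during desilylation. The fallback sets out from 16 and comes back at 18, so that no fluoride step follows acetylation. Bu4NF in THF at 0 °C, then acidic work-up, should give 2-hydroxy-3,6-bis(4-hydroxyphenyl)-1,4-benzoquinone F4. One equivalent of Et3N should then ionise only the far more acidic vinylogous-acid hydroxyl. Acetyl chloride (1 equiv, THF, −78 °C) should acylate this anion at the C2 oxygen faster than the neutral phenols, giving 18.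

Further compounds
F1 | step 4 | 2-isopropoxy-3-Ar-4-[(E)-2-Ar-vinyl]-4-(trimethylsilyloxy)cyclobut-2-en-1-one (racemic) | CC(C)OC1=C(c2ccc(O[Si](C)(C)C(C)(C)C)cc2)C(O[Si](C)(C)C)(/C=C/c2ccc(O[Si](C)(C)C(C)(C)C)cc2)C1=O
F2 | step 4 | 2-isopropoxy-3,6-bis(Ar)-4-(trimethylsilyloxy)phenol | CC(C)Oc1c(O)c(-c2ccc(O[Si](C)(C)C(C)(C)C)cc2)cc(O[Si](C)(C)C)c1-c1ccc(O[Si](C)(C)C(C)(C)C)cc1
F3 | step 6 | 3,6-bis(Ar)benzene-1,2,4-triol | Oc1c(O)c(-c2ccc(O[Si](C)(C)C(C)(C)C)cc2)cc(O)c1-c1ccc(O[Si](C)(C)C(C)(C)C)cc1
F4 | step 8 | 2-hydroxy-3,6-bis(4-hydroxyphenyl)-1,4-benzoquinone | OC1=C(c2ccc(O)cc2)C(=O)C=C(c2ccc(O)cc2)C1=O
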